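## Retrosynthetic overview

- Numbering: five-membered ring C1(CH3)–C2(OAc)–C3–C4(OH)(iPr)–C5, seven-membered ring C5–C6(O-aroyl)–C7=C8(CH3)–C9(=O)–C10–C1. The plan rests on two features: C6 and C9 both carry oxygen and lie 1,4 across C7=C8, which is the C2/C5 pattern of a furan, and C5–C1–C10 is a three-carbon unit whose central carbon (quaternary C1) can begin as the carbonyl of an oxyallyl cation.
- The seven-membered ring is made first: a (4+3) cycloaddition of furan with the oxyallyl cation from tetrabromoacetone forms C5–C6 and C9–C10 and gives a meso ketone with a C6–O–C9 bridge.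
- Desymmetrisation (chiral lithium amide, acetaldehyde aldol) puts C4–C3 on C5. Wittig olefination, directed cyclopropanation and hydrolysis turn the C1 ketone into C1(CH3)(CHO). An aldol closure C2–C3 then makes the five-membered ring, and isopropyl is added to C4.
- The bridge is opened by palladium-catalysed syn delivery of methyl to C8 with loss of C6–O. C9 is oxidised, a singlet-oxygen ene reaction returns oxygen to C6 on the α face and moves the alkene to C7=C8, and two acylations finish.
- β is the face of the C1 methyl of the target, which is also the face of the oxygen bridge in every bridged intermediate; α is the opposite face.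

Key step: step 1

Remark: the (S,S) lithium amide is assumed to remove the exo proton of the methylene that becomes C5; if it selects the other methylene, its (R,R) enantiomer is used and nothing else changes.

## Route

Step 1
Reactants: 1 furan; 2 1,1,3,3-tetrabromoacetone
Product: 4 8-oxabicyclo[3.2.1]oct-6-en-3-one (meso), via dibromo cycloadduct 3 (not isolated)
Conditions: Zn–Cu couple, B(OEt)3, THF, furan in excess, 0 °C to rt; then Zn–Cu couple, NH4Cl, MeOH, −78 °C to rt
Reagents that add atoms: none
Why: Zinc reduces a C–Br bond of 2 and the zinc enolate loses bromide to give a 1,3-dibromo-2-oxyallyl cation, a three-carbon two-π-electron partner that adds across C2 and C5 of furan in a (4+3) cycloaddition, the known reaction of polybromoketone-derived oxyallyl cations with furans. The seven-membered carbocycle closes in this one intermolecular annulation by formation of both new bonds, C5–C6 and C9–C10, at the two termini of the allyl cation (concerted, or by ring closure of the furan-derived cation onto the zinc enolate), and the furan oxygen becomes the C6–O–C9 bridge. The two bridgehead centres C6 and C9 are set cis by the bridge itself, since both bonds must form on one face of the planar furan. The second charge of couple with NH4Cl reduces the two α-bromides of 3 through zinc enolates, which removes the C–Br centres and leaves meso 4. No regio-, diastereo- or enantioselectivity is therefore needed; the only demand is that furan traps the cation faster than it is reduced, which excess furan and the borate additive should secure.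

Step 2
Reactants: 4 8-oxabicyclo[3.2.1]oct-6-en-3-one; 5 acetaldehyde
Product: 7 (1S,2S,5S)-2-[(1R)-1-hydroxyethyl]-8-oxabicyclo[3.2.1]oct-6-en-3-one (side chain on C5 β), via lithium enolate 6 (not isolated)
Conditions: (S,S)-bis(1-phenylethyl)amine·HCl, n-BuLi (2 equiv), THF, −78 °C; 4; then CH3CHO, −78 °C; aq. NH4Cl at −78 °C
Reagents that add atoms: none
Why: Enantioselective deprotonation of the meso ketone by the C2-symmetric chiral lithium amide (LiCl from the salt sharpens the selectivity) gives enolate 6, and its aldol addition through a Zimmerman–Traxler chair on the exo face, syn to the oxygen bridge, sets C5 with the side chain β (axial) and the carbinol centre anti, the latter being removed in step 8.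

Step 3
Reactants: 7 exo aldol
Product: 8 triethylsilyl ether of 7
Conditions: Et3SiOTf, 2,6-lutidine, CH2Cl2, −78 °C
Reagents that add atoms: triethylsilyl trifluoromethanesulfonate, CC[Si](CC)(CC)OS(=O)(=O)C(F)(F)F
Why: Low-temperature silylation with the silyl triflate and a hindered pyridine protects the aldol hydroxyl without retro-aldol or epimerisation of the axial C5 substituent, so that the basic ylide of step 4 cannot trigger retro-aldol.

Step 4
Reactants: 8 silyl ether ketone
Product: 9 methyl enol ether of 8 (C1=CH–OMe; E/Z mixture)
Conditions: Ph3P(CH2OMe)Cl, KN(SiMe3)2, THF, 0 °C; then 8, −78 °C to rt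
Reagents that add atoms: (methoxymethyl)triphenylphosphonium chloride, COC[P+](c1ccccc1)(c1ccccc1)c1ccccc1.[Cl-]
Why: Wittig methoxymethylenation brings in the future C2 as an enol ether; the unstabilised ylide adds to the ketone faster than it enolises it, which keeps C5, and the E/Z mixture is of no consequence because both isomers converge in step 7.

Step 5
Reactants: 9 silyl enol ether
Product: 10 hydroxy enol ether
Conditions: Bu4NF, THF, 0 °C
Reagents that add atoms: none
Why: Fluoride desilylation is basic and leaves the acid-labile enol ether intact, freeing the side-chain hydroxyl that directs step 6.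

Step 6
Reactants: 10 hydroxy enol ether
Product: 11 spiro methoxycyclopropane (cyclopropane CH2 on the β face of C1)
Conditions: Et2Zn, CH2I2, CH2Cl2, −20 to 0 °C
Reagents that add atoms: diiodomethane, ICI
Why: Simmons–Smith cyclopropanation in the Furukawa variant: the zinc alkoxide of the β side chain delivers the carbenoid to the β face of the electron-rich enol ether, which also reacts far faster than the unactivated C7=C8 bond, so C1 is set with the future methyl carbon β and the future formyl carbon α (the OMe centre is a mixture and is lost in step 7).

Step 7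
Reactants: 11 spiro methoxycyclopropane
Product: 13 1,4-diol (C1 carries β-methyl plus α-hydroxymethyl), via hydroxy aldehyde 12 (not isolated)
Conditions: 1 M aq. HCl, THF, 50 °C; then NaHCO3 to pH 7, NaBH4, 0 °C
Reagents that add atoms: water, O
Why: Acid opens the alkoxycyclopropane by protonation of its CH2 group and cleavage of the CH2–C2 bond (geminal alkylation by way of an enol ether cyclopropane), which turns CH2 into the C1 methyl and C2 into a formyl group without touching C1, and borohydride in the same flask takes the hydroxy aldehyde or its lactol to diol 13 so that no C4 ketone is ever exposed to acid, which would epimerise C5.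

Step 8
Reactants: 13 1,4-diol
Product: 14 keto aldehyde (C5 β-acetyl; C1 β-methyl α-formyl)
Conditions: (COCl)2, DMSO, CH2Cl2, −78 °C; Et3N, −78 to 0 °C
Reagents that add atoms: none
Why: Swern oxidation activates both hydroxyls before the base is added, so the 1,4-diol goes to the keto aldehyde without lactol oxidation to a lactone, and triethylamine at low temperature does not epimerise C5.

Step 9
Reactants: 14 keto aldehyde
Product: 16 tricyclic 2β-hydroxy C4 ketone (trans C1–C5 fusion), via lithium enolate 15 (not isolated)
Conditions: LiN(iPr)2, THF, 14 added slowly, −78 to −40 °C; AcOH quench at −78 °C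
Reagents that add atoms: none
Why: Kinetic deprotonation at the acetyl CH3 (C3) and intramolecular aldol addition to the non-enolisable aldehyde close the five-membered ring as in the cyclisation of 1,4-dicarbonyl compounds to 3-hydroxycyclopentanones; the trans arms on C5 and C1 are gauche in the boat form of the oxane ring (the conformation that 2β,3α-disubstituted tropanes adopt), and the forming alkoxide takes the pseudo-equatorial position at C2, cis to the angular methyl as the 17β oxygen of a steroid D ring, so the C2 hydroxyl should be β.

Step 10
Reactants: 16 tricyclic aldol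
Product: 17 2β-triethylsilyl ether of 16
Conditions: Et3SiCl, imidazole, DMF, 0 °C
Reagents that add atoms: chlorotriethylsilane, CC[Si](Cl)(CC)CC
Why: Silylation of the secondary aldol hydroxyl under mild base blocks retro-aldol and β-elimination in the organometallic step.

Step 11
Reactants: 17 silyloxy ketone; 18 isopropylmagnesium chloride
Product: 19 tertiary alcohol (4β-hydroxy 4α-isopropyl)
Conditions: CeCl3 (anhydrous), THF, −78 °C; 18; then 17, −78 °C; aq. NH4Cl
Reagents that add atoms: none
Why: The organocerium reagent adds to the hindered, enolisable cyclopentanone without enolisation or β-hydride reduction, and it attacks C4 on the α face, anti to the angular C1 methyl, the C2 silyloxy group and the oxygen bridge, so the hydroxyl is β and the isopropyl group α.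

Step 12
Reactants: 19 bridged tertiary alcohol
Product: 20 bridge-opened diol (9β-hydroxy 8β-methyl; C6=C7)
Conditions: PdCl2(CH3CN)2 (5 mol %), 1,1'-bis(diphenylphosphino)ferrocene (5 mol %), Me2Zn (3 equiv), ClCH2CH2Cl, 60 °C; aq. NH4Cl
Reagents that add atoms: dimethylzinc, C[Zn]C
Why: Palladium-catalysed alkylative ring opening of an oxabicyclic alkene with a dialkylzinc: methylpalladium adds across C7=C8 on the exo (β) face with methyl on C8, the alkene carbon remote from the crowded C5–C4 flank, and syn β-oxygen elimination breaks C6–O, leaving C6=C7 and the C9 hydroxyl and C8 methyl cis (both β).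

Step 13
Reactants: 20 bridge-opened diol
Product: 21 β,γ-unsaturated C9 ketone
Conditions: Dess–Martin periodinane, NaHCO3, CH2Cl2, 0 °C
Reagents that add atoms: none
Why: Buffered Dess–Martin oxidation converts the secondary C9 alcohol into the ketone under neutral conditions that leave the tertiary alcohol alone and should neither move the β,γ double bond into conjugation nor epimerise C8.

Step 14
Reactants: 21 β,γ-unsaturated ketone
Product: 23 6α-hydroxy enone, via 6α-hydroperoxide 22 (not isolated)
Conditions: O2, tetraphenylporphyrin (cat.), visible light, CH2Cl2, −20 °C; then PPh3, −20 °C to rt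
Reagents that add atoms: dioxygen, O=O
Why: Schenck ene reaction of singlet oxygen with a β,γ-unsaturated ketone, a known route to γ-hydroperoxy enones: only the α face of C6=C7 carries allylic hydrogens, oxygen bonds to C6 on that face while the activated α hydrogen on C8 is removed suprafacially, so the C8 centre of step 12 is relayed to C6 (oxygen α) as the double bond moves to C7=C8, and triphenylphosphine reduces the hydroperoxide to the alcohol.

Step 15
Reactants: 23 6α-hydroxy enone; 24 4-acetoxybenzoic acid
Product: 25 6α-(4-acetoxybenzoate)
Conditions: N,N'-dicyclohexylcarbodiimide, DMAP (cat.), CH2Cl2, 0 °C to rt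
Reagents that add atoms: none
Why: Steglich esterification acylates the secondary allylic C6 hydroxyl, while the hindered tertiary C4 hydroxyl does not react.

Step 16
Reactants: 25 silyl ether ester
Product: 26 C2 alcohol of 25
Conditions: HF·pyridine, pyridine, THF, 0 °C
Reagents that add atoms: none
Why: Pyridine-buffered hydrogen fluoride cleaves the triethylsilyl ether without affecting the aryl acetate, the benzoate or the enone.

Step 17
Reactants: 26 C2 alcohol
Product: 27 2β-acetate (phenol still acetylated)
Conditions: Ac2O, pyridine, DMAP (cat.), CH2Cl2, rt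
Reagents that add atoms: acetic anhydride, CC(=O)OC(C)=O
Why: DMAP-catalysed acetylation esterifies the secondary C2 alcohol, and the tertiary C4 alcohol flanked by the isopropyl group is too hindered to react at room temperature.

Step 18
Reactants: 27 diacetate
Product: 28 target CNP0087181.7
Conditions: NH4OAc, MeOH–H2O (4:1), rt
Reagents that add atoms: none
Why: An aryl acetate is much more electrophilic than an alkyl acetate or a benzoate because phenoxide is the leaving group, so neutral ammonium acetate in aqueous methanol should remove only the phenolic acetate and give the target.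

## Compound list

1 | furan | c1ccoc1 | starting material
2 | 1,1,3,3-tetrabromoacetone | BrC(Br)C(=O)C(Br)Br | starting material
3 | 2,4-dibromo-8-oxabicyclo[3.2.1]oct-6-en-3-one (mixture of C–Br epimers; the cis-diequatorial meso isomer is drawn) | O=C1[C@@H](Br)[C@H]2C=C[C@H](O2)[C@H]1Br | intermediate (not isolated)
4 | (1R,5S)-8-oxabicyclo[3.2.1]oct-6-en-3-one (meso; carbonyl carbon = C1, bridgeheads = C6 and C9) | O=C1C[C@H]2C=C[C@@H](C1)O2 | intermediate
5 | acetaldehyde | CC=O | starting material
6 | lithium enolate of 4 (C1=C5 enolate) | [Li]OC1=C[C@@H]2C=C[C@H](C1)O2 | intermediate (not isolated)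
7 | (1S,2S,5S)-2-[(1R)-1-hydroxyethyl]-8-oxabicyclo[3.2.1]oct-6-en-3-one (side chain on C5 β, syn to the oxygen bridge) | O=C1C[C@H]2C=C[C@H](O2)[C@@H]1[C@@H](C)O | intermediate
8 | triethylsilyl ether of 7 | O=C1C[C@H]2C=C[C@H](O2)[C@@H]1[C@@H](C)O[Si](CC)(CC)CC | intermediate
9 | methyl enol ether of 8 (exocyclic C1=CH–OMe, E/Z mixture, geometry not specified) | COC=C1C[C@H]2C=C[C@H](O2)[C@@H]1[C@@H](C)O[Si](CC)(CC)CC | intermediate
10 | hydroxy enol ether (9 without the silyl group) | COC=C1C[C@H]2C=C[C@H](O2)[C@@H]1[C@@H](C)O | intermediate
11 | spiro methoxycyclopropane at C1 (ring CH2 β, CH(OMe) α; both OMe epimers) | COC1C[C@@]12C[C@H]3C=C[C@H](O3)[C@@H]2[C@@H](C)O | intermediate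
12 | hydroxy aldehyde (C1: methyl β, formyl α; may exist as its lactol) | O=C[C@@]1(C)C[C@H]2C=C[C@H](O2)[C@@H]1[C@@H](C)O | intermediate (not isolated)
13 | 1,4-diol (C1: methyl β, hydroxymethyl α; C5: β 1-hydroxyethyl) | OC[C@@]1(C)C[C@H]2C=C[C@H](O2)[C@@H]1[C@@H](C)O | intermediate
14 | keto aldehyde (C5: β acetyl; C1: methyl β, formyl α) | O=C[C@@]1(C)C[C@H]2C=C[C@H](O2)[C@@H]1C(C)=O | intermediate
15 | lithium enolate of 14 at the acetyl CH3 | O=C[C@@]1(C)C[C@H]2C=C[C@H](O2)[C@@H]1C(=C)O[Li] | intermediate (not isolated)
16 | tricyclic aldol: cyclopentanone trans-fused at C1–C5 to the oxabicycle, 2β-hydroxy, C4 ketone | O[C@H]1CC(=O)[C@H]2[C@@H]3C=C[C@@H](O3)C[C@]12C | intermediate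
17 | 2β-triethylsilyl ether of 16 | CC[Si](CC)(CC)O[C@H]1CC(=O)[C@H]2[C@@H]3C=C[C@@H](O3)C[C@]12C | intermediate
18 | isopropylmagnesium chloride | CC(C)[Mg]Cl | starting material
19 | bridged tertiary alcohol (4β-hydroxy, 4α-isopropyl, 2β-silyloxy) | CC[Si](CC)(CC)O[C@H]1C[C@](O)(C(C)C)[C@H]2[C@@H]3C=C[C@@H](O3)C[C@]12C | intermediate
20 | bridge-opened hydroazulene diol (9β-hydroxy, 8β-methyl, C6=C7, 4β-hydroxy, 2β-silyloxy) | CC[Si](CC)(CC)O[C@H]1C[C@](O)(C(C)C)[C@H]2C=C[C@@H](C)[C@@H](O)C[C@]12C | intermediate
21 | β,γ-unsaturated C9 ketone (8β-methyl, C6=C7) | CC[Si](CC)(CC)O[C@H]1C[C@](O)(C(C)C)[C@H]2C=C[C@@H](C)C(=O)C[C@]12C | intermediate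
22 | 6α-hydroperoxy enone (C7=C8, C9 ketone) | CC[Si](CC)(CC)O[C@H]1C[C@](O)(C(C)C)[C@H]2[C@H](OO)C=C(C)C(=O)C[C@]12C | intermediate (not isolated)
23 | 6α-hydroxy enone | CC[Si](CC)(CC)O[C@H]1C[C@](O)(C(C)C)[C@H]2[C@H](O)C=C(C)C(=O)C[C@]12C | intermediate
24 | 4-acetoxybenzoic acid | CC(=O)Oc1ccc(cc1)C(=O)O | starting material
25 | 6α-(4-acetoxybenzoate), 2β-silyl ether | CC[Si](CC)(CC)O[C@H]1C[C@](O)(C(C)C)[C@H]2[C@H](OC(=O)c3ccc(OC(C)=O)cc3)C=C(C)C(=O)C[C@]12C | intermediate
26 | 2β-alcohol, 6α-(4-acetoxybenzoate) | O[C@H]1C[C@](O)(C(C)C)[C@H]2[C@H](OC(=O)c3ccc(OC(C)=O)cc3)C=C(C)C(=O)C[C@]12C | intermediate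
27 | 2β-acetate, 6α-(4-acetoxybenzoate) | CC(=O)O[C@H]1C[C@](O)(C(C)C)[C@H]2[C@H](OC(=O)c3ccc(OC(C)=O)cc3)C=C(C)C(=O)C[C@]12C | intermediate
28 | CNP0087181.7 (2β-acetoxy, 4β-hydroxy, 4α-isopropyl, 6α-(4-hydroxybenzoyloxy), 1β,8-dimethyl hydroazulen-9-one with C7=C8) | CC(=O)O[C@H]1C[C@](O)(C(C)C)[C@H]2[C@H](OC(=O)c3ccc(O)cc3)C=C(C)C(=O)C[C@]12C | target

## Step count and risks

Total steps: 18. Longest linear sequence: 18 steps, from 1 and 2 to 28; compounds 5, 18 and 24 are purchased.

Steps most likely to fail, in order:

First, step 9. The enolate may add to the other face of the aldehyde, because both faces of C2 are open in the boat-shaped transition state, and the hydroxyl would then be α. In the fallback the configuration at C2 is no longer set by the aldol but by a later ketone reduction. The fallback sets out from 14: the aldol is run as before and the 2α-hydroxy ketone F1 is treated directly with excess isopropylcerium dichloride (from 18 and CeCl3). The α alkoxide can guide the reagent only to the α face of the C4 ketone, which should give the 2α,4β-diol F2. Dess–Martin oxidation of the secondary alcohol gives the C2 ketone F3. NaBH4 in MeOH should attack it on the α face, anti to the angular C1 methyl and the oxygen bridge, to give the 2β,4β-diol F4. Selective silylation of the secondary hydroxyl (Et3SiCl, imidazole) returns to the route at 19.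

Second, step 14. The cis-disubstituted alkene may react slowly, singlet oxygen may abstract the ring-fusion hydrogen on C5 instead of the C8 hydrogen, or C8 may epimerise in 21 before the ene step; each of these would lose the relay of configuration to C6. The fallback sets out from 21 and introduces the oxygen by epoxidation: mCPBA with NaHCO3 in CH2Cl2 should epoxidise C6=C7 on the α face, anti to the β methyl groups on C8 and C1, to give the 6α,7α-epoxy ketone F5. Triethylamine then opens the β,γ-epoxy ketone by E1cB elimination from C8, which returns to the route at 23. On this path the configuration at C8 no longer matters.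

Third, step 2. Enantioselection may erode under external quench, and the axial aldol may undergo retro-aldol or epimerise before it is protected. The fallback separates enantioselection from C–C bond formation. It sets out from 4, which is deprotonated with the same lithium amide in the presence of Me3SiCl (internal quench) to give the trimethylsilyl enol ether F6, whose enantiomeric purity can be checked and raised before use. A Mukaiyama aldol addition of F6 to 5 with BF3·OEt2 in CH2Cl2 at −78 °C, again on the exo face, returns to the route at 7 (as carbinol epimers, which converge at 14).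

Further compounds
F1 | step 9 | 2α-hydroxy epimer of 16 | O[C@@H]1CC(=O)[C@H]2[C@@H]3C=C[C@@H](O3)C[C@]12C
F2 | step 9 | bridged 2α,4β-diol (4α-isopropyl) | O[C@@H]1C[C@](O)(C(C)C)[C@H]2[C@@H]3C=C[C@@H](O3)C[C@]12C
F3 | step 9 | bridged C2 ketone with 4β-hydroxy and 4α-isopropyl | O=C1C[C@](O)(C(C)C)[C@H]2[C@@H]3C=C[C@@H](O3)C[C@]12C
F4 | step 9 | bridged 2β,4β-diol (4α-isopropyl) | O[C@H]1C[C@](O)(C(C)C)[C@H]2[C@@H]3C=C[C@@H](O3)C[C@]12C
F5 | step 14 | 6α,7α-epoxy C9 ketone (8β-methyl, 2β-silyloxy) | CC[Si](CC)(CC)O[C@H]1C[C@](O)(C(C)C)[C@H]2[C@@H]3O[C@@H]3[C@@H](C)C(=O)C[C@]12C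
F6 | step 2 | trimethylsilyl enol ether of 4 (C1=C5) | C[Si](C)(C)OC1=C[C@@H]2C=C[C@H](C1)O2
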